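## The problem

The target is a 2-aryl-4H-chromen-4-one. Ring C (O1, C2, C3, C4, C4a, C8a) is fused to ring A and bonded through C2–C1' to ring B, and each benzene ring carries four oxygen atoms. There is no stereocentre, so the difficulty is regiochemistry and telling seven oxygen atoms apart: five are methylated, while 5-OH and 6'-OH are free. C1' is flanked by 2'-OMe and 6'-OH, so the C2–C1' bond is hindered. Acyl transfer from a di-ortho-substituted benzoate is slow, and 2,6-dioxygenated arylboron reagents tend to lose boron before they couple.

Ring C can open at O1–C2 to a 1,3-diketone. Reclosure on the 5-oxygen turns the 5,6,7-pattern into the 5,7,8-pattern (Wessely–Moser rearrangement), and reclosure of the 6'-OH on C4 exchanges the roles of rings A and B. Hot mineral acid and strong base must therefore be avoided once 5-OH is free.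

The feature the plan uses is that ring A (C4a, C5, C6, C7, C8, C8a) and ring B (C1', C2', C3', C4', C5', C6') are the same ring. Seen from the carbon bonded to the C4–C3–C2 chain, each has an ortho oxygen followed by two methoxy-bearing carbons (5-O, 6-OMe, 7-OMe and 2'-OMe, 3'-OMe, 4'-OMe), then a CH (C8 and C5'), then the second ortho oxygen (O1 and 6'-OH). They differ only by the methyl group missing on the 5-oxygen. In the 5-O-methyl ether 9 the open-chain diketone is therefore symmetric, the exchange of rings A and B returns the same compound, and both rings come from one phenol, 3,4,5-trimethoxyphenol 1, whose two ortho positions are equivalent.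

## Retrosynthesis

**Target 10 to flavone 9.** No skeletal bond is cut; the 5-OH is traced back to a 5-OMe. Against carrying a special protecting group on the 5-oxygen, this makes ring A and ring B identical in 9, so every ring-C closure and ring exchange on the way to 9 is degenerate. The forward step must remove one methyl group out of six. Only the 5-methoxy oxygen can sit in a six-membered chelate with the C4 carbonyl, so a Lewis acid should find it.

**Flavone 9 to coumarin 5 and aryllithium 7.** The C2–C1' bond is cut, the C4 carbonyl is written as a methyl enol ether and the 6'-OH as a MOM ether. The neighbouring cut at C2–C3 (Claisen or Baker–Venkataraman) needs two differently functionalised ring pieces and a hindered acyl transfer. The present cut makes the hindered bond by carbonyl addition of an aryllithium, and puts one ring plus all three ring-C carbons into 4,5,6,7-tetramethoxycoumarin 5. The lactone carbonyl of 5 becomes C2 and its methoxy-bearing carbon becomes C4. Because the two aryl groups are the same, it does not matter whether the coumarin ring ends up as ring A or ring B. The forward reaction needs 1,2-addition at the lactone carbonyl, a single addition, and acid to convert the adduct into 9.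

**Aryllithium 7 to MOM ether 6 to phenol 1.** The C–Li bond is traced to the C–H between OMOM and OMe in 1,2,3-trimethoxy-5-(methoxymethoxy)benzene 6, which is the only kind of ring hydrogen present. Compound 6 is the MOM ether of 1.

**Coumarin 5 to hydroxycoumarin 4 to phenol 1 and Meldrum's acid 2.** The enol ether O–CH3 bond is cut to give 4-hydroxy-5,6,7-trimethoxycoumarin 4. Then the ester bond O1–C2 and the aryl–carbonyl bond C4–C4a of the coumarin are cut, giving 1 and a malonyl unit from 2. The forward ring closure is an intramolecular Friedel–Crafts acylation at either of two equivalent ortho positions. The whole skeleton of 10 is thus two molecules of 1 and the three carbons of 2.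

## Roads not taken

**Alternative 1:** Baker–Venkataraman, the most obvious route. The cut is C2–C3 and O1–C2. 1-(6-Hydroxy-2,3,4-trimethoxyphenyl)ethan-1-one A1 would be O-acylated with 6-(benzyloxy)-2,3,4-trimethoxybenzoyl chloride A2 to ester A3. Base-induced acyl migration would give the 1,3-diketone A4; acid cyclodehydration and hydrogenolysis would give 9, which is then demethylated as in the chosen route. A2 needs its own protected multi-step synthesis from 1, and the migrating acyl group is di-ortho-substituted. The sequence treats two identical rings as different and is about three steps longer.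

**Alternative 2:** lactone bridge. The cut is C2–C1', made within a tether. 5,6,7-Trimethoxy-4-oxo-4H-chromene-3-carboxylic acid A5 would be esterified with 1 to the aryl ester A6. Intramolecular dehydrogenative coupling of chromone C2–H with the ortho C–H of the aryl ester (Pd(OAc)2, divalent palladium, AgOAc as oxidant) would give the lactone-bridged tetracycle A7, which hydrolytic decarboxylation would open to 9. The 6'-OH and C3 are well placed for a one-carbon bridge. However, A5 needs three steps (C-acetylation, Vilsmeier formylation–cyclisation, oxidation) before the ester is made. The aryl ester prefers the conformation that holds the arene away from C2, and the bridge carbon must be removed again. The chosen route reaches 9 in half the steps without a transition metal.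

**Alternative 3:** ring A by electrocyclisation. The cut is C4a–C5 and the ring A π-system. A squaric-acid-derived cyclobutenone bonded to C6 of a 2-aryl-4-pyranone, A8, would open thermally (4π) to a dienylketene. 6π-Electrocyclisation onto the pyranone C5=C6 bond and tautomerisation would give the 5-hydroxy-6,7-dimethoxyflavone MOM ether A9, and acid would release 10. The 5-OH is born free from the ketene carbon, which is attractive. But A8 requires a 6-metallated 2-aryl-4-pyranone and a 4-halocyclobutenone, and it still contains the hindered C2–C1' bond, so its preparation would be longer than the whole chosen route.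

Key step: step 4

Assumption: rotation about the C2–C1' bond is taken as fast at room temperature, so the target is treated as achiral; compounds 1 and 2 and all reagents are commercial.

## Steps

Step 1
Reactants: 1 3,4,5-trimethoxyphenol; 2 Meldrum's acid (2,2-dimethyl-1,3-dioxane-4,6-dione)
Product: 4 4-hydroxy-5,6,7-trimethoxy-2H-chromen-2-one, via aryl hydrogen malonate 3 (not isolated)
Conditions: 2 (1.1 equiv), toluene, 100 °C; concentrate; then Eaton's reagent (P2O5 in MeSO3H), 70 °C
Reagents that add atoms: none
Why: The phenol opens Meldrum's acid with loss of acetone to the malonic half ester 3; Eaton's reagent then effects intramolecular Friedel–Crafts acylation at either of the two equivalent ortho positions (each para to a methoxy group), and the product enolises to the 4-hydroxycoumarin.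

Step 2
Reactants: 4 4-hydroxy-5,6,7-trimethoxy-2H-chromen-2-one
Product: 5 4,5,6,7-tetramethoxy-2H-chromen-2-one
Conditions: Me2SO4, K2CO3, acetone, reflux
Reagents that add atoms: dimethyl sulfate, COS(=O)(=O)OC
Why: Williamson-type O-alkylation of the vinylogous carboxylate of a 4-hydroxycoumarin; a hard methylating agent with K2CO3 in acetone should favour the 4-oxygen over C3.

Step 3
Reactants: 1 3,4,5-trimethoxyphenol
Product: 6 1,2,3-trimethoxy-5-(methoxymethoxy)benzene
Conditions: NaH, THF–DMF, 0 °C; then MOMCl, 0 °C to rt
Reagents that add atoms: chloromethyl methyl ether (MOMCl), COCCl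
Why: Williamson etherification of the sodium phenoxide; the MOM group is both the protecting group for the future 6'-OH and the directing group for the metalation in step 4.

Step 4
Reactants: 6 1,2,3-trimethoxy-5-(methoxymethoxy)benzene; 5 4,5,6,7-tetramethoxy-2H-chromen-2-one
Product: 9 2-(6-hydroxy-2,3,4-trimethoxyphenyl)-5,6,7-trimethoxy-4H-chromen-4-one, via aryllithium 7 (not isolated), via ring-opened enone phenoxide 8 (not isolated)
Conditions: 6, n-BuLi (1.1 equiv), THF, 0 °C; then 5 (0.9 equiv), THF, −78 to 0 °C; then AcOH, concd aq HCl, 60 °C
Reagents that add atoms: water, O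
Why: Directed ortho-metalation of 6 should give 7 at the only kind of C–H present, which lies between OMOM and OMe. Aryllithium 7 adds to the lactone carbonyl of 5 and the tetrahedral intermediate opens to phenoxide 8; the closest known reaction type is the addition of aryl Grignard or aryllithium reagents to coumarins, which gives 2-arylbenzopyrylium (flavylium) salts on acidification. Acid then removes the MOM group and recloses ring C by attack of the phenol oxygen on the new ketone (6-exo-trig hemiketal). Loss of water gives the 4-methoxy-2-arylbenzopyrylium ion, and water adds at C4 and expels methanol to give the chromen-4-one; the atom bookkeeping follows this pathway, in which the C4 oxygen of 9 comes from water. The other closure (6-endo-trig addition–elimination of the freed phenol of the incoming ring at the methoxy-bearing carbon) and cyclodehydration of the 1,3-diketone formed if the enol ether hydrolyses first both also give 9, because the two aryl groups are the same 6-hydroxy-2,3,4-trimethoxyphenyl group. No stereocentre is formed. The step needs attack at the lactone carbonyl rather than at C4 or H-3, and a single addition. C4 is the donor-substituted end of a vinylogous carbonate and is shielded by its own methoxy group and the peri 5-OMe, and the ketone in 8 is a di-ortho-substituted aryl vinylogous ester that a second hindered aryllithium should not reach.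

Step 5
Reactants: 9 2-(6-hydroxy-2,3,4-trimethoxyphenyl)-5,6,7-trimethoxy-4H-chromen-4-one
Product: 10 5-hydroxy-2-(6-hydroxy-2,3,4-trimethoxyphenyl)-6,7-dimethoxy-4H-chromen-4-one (5,6'-dihydroxy-6,7,2',3',4'-pentamethoxyflavone)
Conditions: BCl3 (1 M in CH2Cl2, 3 equiv), CH2Cl2, −78 to 0 °C; then H2O
Reagents that add atoms: none
Why: Chelation-controlled Lewis acid demethylation of a 5-methoxyflavone: boron bound to the C4 carbonyl holds the 5-methoxy oxygen in a six-membered chelate and chloride removes its methyl group. The 6'-OH only consumes one equivalent as an aryloxyboron species with no neighbouring methoxy group, and the absence of hot protic acid avoids opening of ring C.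

## Compound list

1 | 3,4,5-trimethoxyphenol | COc1cc(O)cc(OC)c1OC | starting material
2 | Meldrum's acid (2,2-dimethyl-1,3-dioxane-4,6-dione) | CC1(C)OC(=O)CC(=O)O1 | starting material
3 | 3-oxo-3-(3,4,5-trimethoxyphenoxy)propanoic acid | COc1cc(OC(=O)CC(O)=O)cc(OC)c1OC | intermediate (not isolated)
4 | 4-hydroxy-5,6,7-trimethoxy-2H-chromen-2-one | COc1cc2oc(=O)cc(O)c2c(OC)c1OC | intermediate
5 | 4,5,6,7-tetramethoxy-2H-chromen-2-one | COc1cc2oc(=O)cc(OC)c2c(OC)c1OC | intermediate
6 | 1,2,3-trimethoxy-5-(methoxymethoxy)benzene | COCOc1cc(OC)c(OC)c(OC)c1 | intermediate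
7 | [6-(methoxymethoxy)-2,3,4-trimethoxyphenyl]lithium | [Li]c1c(OCOC)cc(OC)c(OC)c1OC | intermediate (not isolated)
8 | lithium 2-[(1E)-1-methoxy-3-[6-(methoxymethoxy)-2,3,4-trimethoxyphenyl]-3-oxoprop-1-en-1-yl]-3,4,5-trimethoxyphenolate | [Li+].[O-]c1cc(OC)c(OC)c(OC)c1/C(OC)=C\C(=O)c1c(OCOC)cc(OC)c(OC)c1OC | intermediate (not isolated)
9 | 2-(6-hydroxy-2,3,4-trimethoxyphenyl)-5,6,7-trimethoxy-4H-chromen-4-one | COc1cc(O)c(-c2cc(=O)c3c(OC)c(OC)c(OC)cc3o2)c(OC)c1OC | intermediate
10 | 5-hydroxy-2-(6-hydroxy-2,3,4-trimethoxyphenyl)-6,7-dimethoxy-4H-chromen-4-one | COc1cc(O)c(-c2cc(=O)c3c(O)c(OC)c(OC)cc3o2)c(OC)c1OC | target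

## Step count and risks

Total step count: 5. Longest linear sequence: 4 steps (steps 1, 2, 4, 5); step 3 is a one-step branch that joins at step 4.

**Step 4 (key step).** The most likely failure is proton transfer instead of addition: the aryllithium may remove H-3 of 5, the α-hydrogen of a β-alkoxyacrylate, and return both partners. Less likely are attack at C4 with loss of methoxide, and a stall of the acid phase at the enol ether or diketone stage. The fallback sets out from 6 and 1 and returns at 9 by the classical acyl-transfer route:
- Phenol 1 is C-acetylated (AcOH, BF3·OEt2, 90 °C) to 1-(6-hydroxy-2,3,4-trimethoxyphenyl)ethan-1-one F1.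
- Aryllithium 7, made from 6 as before, is quenched with CO2 to 6-(methoxymethoxy)-2,3,4-trimethoxybenzoic acid F2.
- F1 and F2 are joined (EDC·HCl, DMAP, CH2Cl2) to 2-acetyl-3,4,5-trimethoxyphenyl 6-(methoxymethoxy)-2,3,4-trimethoxybenzoate F3.
- Baker–Venkataraman rearrangement (KOH, pyridine, 50 °C) gives 1-(6-hydroxy-2,3,4-trimethoxyphenyl)-3-[6-(methoxymethoxy)-2,3,4-trimethoxyphenyl]propane-1,3-dione F4.
- AcOH with concd aq HCl at 60 °C removes the MOM group and cyclodehydrates to 9; the direction of closure is again immaterial.

**Step 5.** The most likely failure is loss of selectivity. After the 5-methyl group is gone, the boron chelate can pass the Lewis acid on to the neighbouring 6-OMe. The aryloxyboron species at the 6'-oxygen also uses up reagent and may carry it into ring B. Acid formed on warming could open ring C and scramble the substitution pattern. The fallback sets out from 9 and returns at 10 by protecting first: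
- Acetylation (Ac2O, pyridine) gives 2-(5,6,7-trimethoxy-4-oxo-4H-chromen-2-yl)-3,4,5-trimethoxyphenyl acetate F5.
- Chelation-controlled demethylation with AlCl3 in MeCN at rt gives 2-(5-hydroxy-6,7-dimethoxy-4-oxo-4H-chromen-2-yl)-3,4,5-trimethoxyphenyl acetate F6.
- Mild methanolysis (K2CO3, MeOH, 0 °C) gives 10.

**Step 2.** The most likely failure is alkylation at the wrong atom of the ambident anion, either at the lactone carbonyl oxygen or at C3. The fallback sets out from 4 and returns at 5 by addition–elimination instead of alkylation:
- POCl3 with Et3N gives 4-chloro-5,6,7-trimethoxy-2H-chromen-2-one F7.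
- NaOMe in MeOH (0 °C to rt) replaces chloride at C4 to give 5.

## Further compounds

F1 | step 4 | 1-(6-hydroxy-2,3,4-trimethoxyphenyl)ethan-1-one | CC(=O)c1c(O)cc(OC)c(OC)c1OC
F2 | step 4 | 6-(methoxymethoxy)-2,3,4-trimethoxybenzoic acid | COCOc1cc(OC)c(OC)c(OC)c1C(O)=O
F3 | step 4 | 2-acetyl-3,4,5-trimethoxyphenyl 6-(methoxymethoxy)-2,3,4-trimethoxybenzoate | CC(=O)c1c(OC(=O)c2c(OCOC)cc(OC)c(OC)c2OC)cc(OC)c(OC)c1OC
F4 | step 4 | 1-(6-hydroxy-2,3,4-trimethoxyphenyl)-3-[6-(methoxymethoxy)-2,3,4-trimethoxyphenyl]propane-1,3-dione | COCOc1cc(OC)c(OC)c(OC)c1C(=O)CC(=O)c1c(O)cc(OC)c(OC)c1OC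
F5 | step 5 | 2-(5,6,7-trimethoxy-4-oxo-4H-chromen-2-yl)-3,4,5-trimethoxyphenyl acetate | CC(=O)Oc1cc(OC)c(OC)c(OC)c1-c1cc(=O)c2c(OC)c(OC)c(OC)cc2o1
F6 | step 5 | 2-(5-hydroxy-6,7-dimethoxy-4-oxo-4H-chromen-2-yl)-3,4,5-trimethoxyphenyl acetate | CC(=O)Oc1cc(OC)c(OC)c(OC)c1-c1cc(=O)c2c(O)c(OC)c(OC)cc2o1
F7 | step 2 | 4-chloro-5,6,7-trimethoxy-2H-chromen-2-one | COc1cc2oc(=O)cc(Cl)c2c(OC)c1OC
A1 | alternative 1 | 1-(6-hydroxy-2,3,4-trimethoxyphenyl)ethan-1-one | CC(=O)c1c(O)cc(OC)c(OC)c1OC
A2 | alternative 1 | 6-(benzyloxy)-2,3,4-trimethoxybenzoyl chloride | COc1cc(OCc2ccccc2)c(C(Cl)=O)c(OC)c1OC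
A3 | alternative 1 | 2-acetyl-3,4,5-trimethoxyphenyl 6-(benzyloxy)-2,3,4-trimethoxybenzoate | CC(=O)c1c(OC(=O)c2c(OCc3ccccc3)cc(OC)c(OC)c2OC)cc(OC)c(OC)c1OC
A4 | alternative 1 | 1-[6-(benzyloxy)-2,3,4-trimethoxyphenyl]-3-(6-hydroxy-2,3,4-trimethoxyphenyl)propane-1,3-dione | COc1cc(OCc2ccccc2)c(C(=O)CC(=O)c2c(O)cc(OC)c(OC)c2OC)c(OC)c1OC
A5 | alternative 2 | 5,6,7-trimethoxy-4-oxo-4H-chromene-3-carboxylic acid | COc1cc2occ(C(O)=O)c(=O)c2c(OC)c1OC
A6 | alternative 2 | 3,4,5-trimethoxyphenyl 5,6,7-trimethoxy-4-oxo-4H-chromene-3-carboxylate | COc1cc2occ(C(=O)Oc3cc(OC)c(OC)c(OC)c3)c(=O)c2c(OC)c1OC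
A7 | alternative 2 | 1,2,3,8,9,10-hexamethoxy-6H,7H-chromeno[4,3-b]chromene-6,7-dione | COc1cc2oc3c(c(=O)c2c(OC)c1OC)c(=O)oc1cc(OC)c(OC)c(OC)c13
A8 | alternative 3 | 2-(2,3-dimethoxy-4-oxocyclobut-2-en-1-yl)-6-[6-(methoxymethoxy)-2,3,4-trimethoxyphenyl]-4H-pyran-4-one (racemic) | COCOc1cc(OC)c(OC)c(OC)c1-c1cc(=O)cc(o1)C1C(=O)C(OC)=C1OC
A9 | alternative 3 | 5-hydroxy-6,7-dimethoxy-2-[6-(methoxymethoxy)-2,3,4-trimethoxyphenyl]-4H-chromen-4-one | COCOc1cc(OC)c(OC)c(OC)c1-c1cc(=O)c2c(O)c(OC)c(OC)cc2o1
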